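## Retrosynthetic overview
1. The target **1**, (R)-farnesyl-3,5-dimethylorsellinic acid, has a single quaternary stereocentre. I disconnect it at the C–farnesyl bond to 3,5-dimethylorsellinic acid (DMOA, **2**) and farnesyl diphosphate (FPP, **3**). An aromatic prenyltransferase does this dearomative C-farnesylation in the last step and sets the stereocentre.
2. **2** is made from orsellinic acid (**4**) by benzyl protection, 3,5-dibromination, double Pd-catalysed methylation and one neutral hydrogenolysis.
3. **3** is made from (E,E)-farnesol (**5**) via farnesyl chloride and diphosphorylation.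
4. No ring is built. The only ring is the commercial arene of **4**, and it is dearomatised in the final step.

**Assumptions.** (i) The route is written for a prenyltransferase that delivers the (R)-quaternary centre drawn in the target; I read the SMILES as 6R, the natural-series configuration. (ii) The target is drawn as the dienone–enol tautomer, and I keep that form.

## Route

**Step 1**
Reactants: **4** orsellinic acid (2,4-dihydroxy-6-methylbenzoic acid); **6** benzyl bromide
Product: **7** benzyl 2,4-bis(benzyloxy)-6-methylbenzoate
Conditions: BnBr (3.4 equiv), K2CO3, DMF, 60 °C, 12 h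
Reagents that add atoms: benzyl bromide, BrCc1ccccc1
Why: Williamson O-alkylation of both phenols and the carboxylate gives one protecting-group type, removable later by neutral hydrogenolysis, so the decarboxylation-prone resorcylic acid never meets hydrolytic conditions.

**Step 2**
Reactants: **7**; **8** N-bromosuccinimide
Product: **9** benzyl 3,5-dibromo-2,4-bis(benzyloxy)-6-methylbenzoate
Conditions: NBS (2.2 equiv), MeCN, 0 °C → rt, dark, 3 h
Reagents that add atoms: NBS, O=C1CCC(=O)N1Br
Why: electrophilic aromatic bromination. C3 and C5 are the only free ring positions and both are activated by two ortho/para OBn groups, and polar solvent in the dark avoids benzylic bromination of the ring CH3.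

**Step 3**
Reactants: **9**; **10** trimethylboroxine
Product: **11** benzyl 2,4-bis(benzyloxy)-3,5,6-trimethylbenzoate
Conditions: Me3B3O3 (1.5 equiv), Pd(OAc)2 (10 mol%), SPhos (20 mol%), K3PO4, dioxane, 100 °C, 16 h
Reagents that add atoms: trimethylboroxine, CB1OB(C)OB(C)O1
Why: Suzuki–Miyaura methylation. The bulky biaryl phosphine ligand handles the di-ortho-substituted aryl bromides, and the benzyl ethers and the hindered benzyl ester survive the mild base.

**Step 4**
Reactants: **11**
Product: **2** 3,5-dimethylorsellinic acid (2,4-dihydroxy-3,5,6-trimethylbenzoic acid)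
Conditions: H2 (1 atm), 10% Pd/C, EtOAc/MeOH 1:1, rt, 6 h; filter and concentrate below 30 °C
Reagents that add atoms: none (H2 only)
Why: hydrogenolysis cleaves two aryl benzyl ethers and the benzyl ester at rt, giving the free acid without heat or acid or base, so there is no decarboxylation. No alkenes are present yet.

**Step 5**
Reactants: **5** (2E,6E)-farnesol; **12** N-chlorosuccinimide
Product: **13** (2E,6E)-farnesyl chloride, (2E,6E)-1-chloro-3,7,11-trimethyldodeca-2,6,10-triene
Conditions: NCS (1.2 equiv), Me2S (1.3 equiv), CH2Cl2, −30 → 0 °C, 2 h; use crude immediately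
Reagents that add atoms: NCS, O=C1CCC(=O)N1Cl
Why: Corey–Kim chlorination. The primary alkoxysulfonium is displaced by chloride (SN2) at low temperature, so the E,E-geometry is kept with no SN2′ transposition and no polyene cyclisation.

**Step 6**
Reactants: **13**; **14** tris(tetra-n-butylammonium) hydrogen pyrophosphate
Product: **3** (2E,6E)-farnesyl diphosphate (isolated as its tris-ammonium salt)
Conditions: (Bu4N)3HP2O7 (2.5 equiv), MeCN, rt, 3 h; then Dowex AG50W-X8 (NH4+ form) ion exchange and lyophilisation
Reagents that add atoms: (Bu4N)3HP2O7, CCCC[N+](CCCC)(CCCC)CCCC (×3) with OP(=O)([O-])OP(=O)([O-])[O-]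
Why: SN2 displacement of the allylic chloride by the pyrophosphate nucleophile (Davisson diphosphorylation), with the trisubstituted alkenes untouched.

**Step 7 (key step, enzymatic)**
Reactants: **2** DMOA; **3** FPP
Product: **1** (R)-farnesyl-DMOA, the target
Conditions: aromatic prenyltransferase (UbiA-type, EC 2.5.1.-, chosen by screening for the (R)-dienone; yeast microsomes), 50 mM Tris-HCl pH 7.5, 10 mM MgCl2, 5% DMSO, **2** (1 mM), **3** (1.5 mM), 30 °C, 16 h. Then acidify to pH 3 at 0 °C, extract with EtOAc, and purify by RP-HPLC (C18, MeCN/H2O with 0.1% HCO2H).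
Reagents that add atoms: none (the farnesyl group comes from reactant **3**; Mg2+ is only a cofactor, and pyrophosphate is the leaving group)
Why: this is enzymatic Friedel–Crafts-type dearomative C-prenylation. Mg2+ ionises FPP to the allylic cation, and the enzyme presents the prochiral, methyl-bearing C5 of DMOA (ortho to the 4-OH) to C1 of the cation. Only that face reacts, which sets the single quaternary stereocentre with (E,E)-geometry retained. The chemistry parallels the natural DMOA-derived meroterpenoid pathway.

## Checks
- **Structure:** **1** is a cyclohexa-2,4-dienone with C6 carrying CH3 and (E,E)-farnesyl, a 3-OH, a 4-COOH, and 2- and 5-CH3, as in the target SMILES.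
- **Formula:** DMOA C10H12O4 + C15H25 − H = C25H36O4, which matches the target.
- **Stereocentre:** the only stereocentre is formed in the last step and is never exposed to later chemistry.
- **Protecting groups and sensitive groups:** benzyl groups are removed before any alkene is present. The polyene and the acid are never exposed to H2, strong acid or heat.

## Compound list
1 | (R)-farnesyl-DMOA (target) | CC(C)=CCC/C(C)=C/CC/C(C)=C/C[C@@]1(C)C(=O)C(C)=C(O)C(C(=O)O)=C1C | target
2 | 3,5-dimethylorsellinic acid (DMOA) | Cc1c(C)c(O)c(C)c(O)c1C(=O)O | intermediate
3 | (2E,6E)-farnesyl diphosphate | CC(C)=CCC/C(C)=C/CC/C(C)=C/COP(=O)(O)OP(=O)(O)O | intermediate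
4 | orsellinic acid | Cc1cc(O)cc(O)c1C(=O)O | starting material
5 | (2E,6E)-farnesol | CC(C)=CCC/C(C)=C/CC/C(C)=C/CO | starting material
6 | benzyl bromide | BrCc1ccccc1 | starting material
7 | benzyl 2,4-bis(benzyloxy)-6-methylbenzoate | Cc1cc(OCc2ccccc2)cc(OCc2ccccc2)c1C(=O)OCc1ccccc1 | intermediate
8 | N-bromosuccinimide | O=C1CCC(=O)N1Br | starting material
9 | benzyl 3,5-dibromo-2,4-bis(benzyloxy)-6-methylbenzoate | Cc1c(Br)c(OCc2ccccc2)c(Br)c(OCc2ccccc2)c1C(=O)OCc1ccccc1 | intermediate
10 | trimethylboroxine | CB1OB(C)OB(C)O1 | starting material
11 | benzyl 2,4-bis(benzyloxy)-3,5,6-trimethylbenzoate | Cc1c(C)c(OCc2ccccc2)c(C)c(OCc2ccccc2)c1C(=O)OCc1ccccc1 | intermediate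
12 | N-chlorosuccinimide | O=C1CCC(=O)N1Cl | starting material
13 | (2E,6E)-farnesyl chloride | CC(C)=CCC/C(C)=C/CC/C(C)=C/CCl | intermediate
14 | tris(tetra-n-butylammonium) hydrogen pyrophosphate | CCCC[N+](CCCC)(CCCC)CCCC.CCCC[N+](CCCC)(CCCC)CCCC.CCCC[N+](CCCC)(CCCC)CCCC.OP(=O)([O-])OP(=O)([O-])[O-] | starting material

## Totals
Total steps: 7. Longest linear sequence: 5 (4 → 7 → 9 → 11 → 2 → 1). The farnesol branch is 3 steps (5 → 13 → 3) and joins at step 7.

## Three steps most likely to fail
1. **Step 7 (membrane-bound prenyltransferase: low turnover, or scale and ee uncertainty).**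
   Fallback: replace the enzyme with a chemical route. Do a dearomative C-farnesylation of the allyl ester of **2** with farnesyl bromide, separate the C5-farnesylated isomer from C3- and O-alkylated products, resolve the enantiomers by preparative chiral HPLC, and remove the allyl ester with Pd(PPh3)4/morpholine.
2. **Step 3 (double Suzuki methylation of a hindered dibromide: mono-methylation or hydrodebromination).**
   Fallback: skip the halogenation and coupling. Do a double Mannich aminomethylation of benzyl orsellinate at C3 and C5, then hydrogenolyse the bis(aminomethyl) compound (H2, Pd/C) to install both methyls and remove the benzyl ester in one step.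
3. **Step 6 (diphosphorylation and purification of the acid-labile FPP).**
   Fallback: make **3** enzymatically from farnesol with an isoprenoid alcohol kinase and a farnesyl-phosphate kinase (ATP), then run step 7 directly on the buffered mixture.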